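**Retrosynthetic overview**

- The C6 prenyl group goes in last, by aromatic Claisen rearrangement of the 7-O-(1,1-dimethylallyl) ether of 8-[(2R)-2-hydroxy-3-methylbut-3-enyl]orobol; C8 is already occupied, so only C6 can accept it.
- Key bond: the C–O bond at the stereocentre, made by an enantioselective ene-like oxygenation of the C8 prenyl group of tetra-O-acetyl-8-prenylorobol with a chiral oxoammonium salt (new), followed by N–O cleavage and deacetylation.
- Tetra-O-acetyl-8-prenylorobol comes from Claisen rearrangement (to C8) of 7-O-(1,1-dimethylallyl)orobol with acetylation in the same flask; the ether comes from palladium-catalysed O-allylation of orobol.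
- Orobol comes from phloroglucinol and 3,4-dihydroxyphenylacetic acid in one pot.
- Ring order: rings A and B are the two purchased arenes; ring C (the pyranone) is the only ring formed, in step 1, by O1–C2 closure.

**Assumptions**

- tert-Butyl (2-methylbut-3-en-2-yl) carbonate is taken as a catalogue reagent.
- The chiral oxoammonium salt of step 4 is a new reagent, made beforehand from its known, resolved nitroxyl radical; its amine is recovered after the step.
- The sense of induction of that reagent is unknown; the enantiomer that delivers the (R) alcohol is identified with a model alkene, and the route is written for it.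

Orobol numbering is used throughout: 5 and 7 on ring A, 3' and 4' on ring B. The target stereocentre is (R).

**Route**

Step 1
Reactants: 1 phloroglucinol; 2 3,4-dihydroxyphenylacetic acid
Product: 4 orobol (3-(3,4-dihydroxyphenyl)-5,7-dihydroxy-4H-chromen-4-one), via deoxybenzoin 3 (not isolated)
Conditions: BF3·OEt2 (solvent), 85 °C, 2 h; then DMF, MsCl, 70 °C, 2 h; aqueous work-up
Reagents that add atoms: N,N-dimethylformamide, CN(C)C=O (its formyl carbon becomes C2)
Why: Friedel–Crafts acylation of the symmetric triol gives one deoxybenzoin, which the DMF/MsCl Vilsmeier-type reagent C-formylates and closes to the pyranone by O1–C2 bond formation, both ortho hydroxyls being equivalent.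

Step 2
Reactants: 4 orobol; 5 tert-butyl (2-methylbut-3-en-2-yl) carbonate (1.05 equiv)
Product: 6 7-O-(1,1-dimethylallyl)orobol
Conditions: Pd(PPh3)4 (5 mol%), THF, 0 °C → rt, argon
Reagents that add atoms: tert-butyl (2-methylbut-3-en-2-yl) carbonate 5, C=CC(C)(C)OC(=O)OC(C)(C)C
Why: Tsuji–Trost decarboxylative O-allylation, in which zerovalent palladium ionises the carbonate, the released tert-butoxide deprotonates the most acidic hydroxyl (7-OH, a vinylogous acid) and the phenoxide attacks the more substituted allyl terminus under kinetic control.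

Step 3
Reactants: 6 7-O-(1,1-dimethylallyl)orobol
Product: 9 tetra-O-acetyl-8-prenylorobol (5,7,3',4'-tetraacetate), via 7-O-(1,1-dimethylallyl)orobol 5,3',4'-triacetate 7 (not isolated), via 8-prenylorobol 5,3',4'-triacetate 8 (not isolated)
Conditions: Ac2O (8 equiv), 4-(dimethylamino)pyridine (0.2 equiv), N,N-diethylaniline, 25 °C, 3 h; then 140 °C, 4 h
Reagents that add atoms: acetic anhydride, CC(=O)OC(C)=O
Why: After acetylation of the free hydroxyls, an aromatic Claisen rearrangement of the aryl 1,1-dimethylallyl ether delivers a normal prenyl group to C8 (the C7–C8 bond has the higher double-bond character in chromones and C6 is flanked by the 5-acetoxy group), and the freed 7-OH is acetylated at once so it cannot add to the prenyl double bond.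

Step 4
Reactants: 9 tetra-O-acetyl-8-prenylorobol; 10 trans-2,5-dimethyl-1-oxo-2,5-diphenylpyrrolidin-1-ium tetrafluoroborate (1.2 equiv) of the required handedness
Product: 12 tetra-O-acetyl-8-[(2R)-2-hydroxy-3-methylbut-3-en-1-yl]orobol, via N-alkoxyammonium tetrafluoroborate 11 (not isolated)
Conditions: 10, MeCN, −20 °C, 12 h; then Zn dust, NaOAc, AcOH–THF–H2O, 40 °C
Reagents that add atoms: oxoammonium salt 10, O=[N+]1C(C)(c2ccccc2)CCC1(C)c1ccccc1.F[B-](F)(F)F (its oxygen becomes the hydroxyl oxygen)
Why: Proposed new method: an enantioselective ene-like addition of a chiral oxoammonium cation, in which the electrophilic oxygen of N=O+ bonds to the less substituted alkene carbon while a methyl hydrogen passes to nitrogen through a highly asynchronous six-membered transition state with cationic character at the tertiary carbon (hence only the transposed 1,1-disubstituted alkene, and no reaction at the electron-poor chromone double bond or the aryl acetates), the phenyl/methyl quadrants that flank N=O in the C2-symmetric reagent admitting the alkene through one face only and so setting the (R) centre (C2 symmetry makes both faces of N=O the same and leaves nitrogen non-stereogenic in the adduct), after which Zn/AcOH cleaves the N–O bond and leaves the new C–O bond alone; the closest known reaction is the racemic ene-like addition of the achiral 4-acetamido-2,2,6,6-tetramethylpiperidine oxoammonium tetrafluoroborate to trisubstituted alkenes, which gives allylic alkoxyamines with the same double-bond shift, and chiral oxoammonium salts are so far known only as oxidants for kinetic resolution of secondary alcohols.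

Step 5
Reactants: 12 tetra-O-acetyl-8-[(2R)-2-hydroxy-3-methylbut-3-en-1-yl]orobol
Product: 13 8-[(2R)-2-hydroxy-3-methylbut-3-en-1-yl]orobol
Conditions: K2CO3 (0.2 equiv), MeOH, 0 °C → rt, argon
Reagents that add atoms: none
Why: Base-catalysed transesterification (Zemplén-type methanolysis) removes the four aryl acetates as methyl acetate and does not involve the carbinol centre.

Step 6
Reactants: 13 8-[(2R)-2-hydroxy-3-methylbut-3-en-1-yl]orobol; 5 tert-butyl (2-methylbut-3-en-2-yl) carbonate (1.1 equiv)
Product: 14 7-O-(1,1-dimethylallyl)-8-[(2R)-2-hydroxy-3-methylbut-3-en-1-yl]orobol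
Conditions: Pd(PPh3)4 (5 mol%), THF, 0 °C, argon
Reagents that add atoms: tert-butyl (2-methylbut-3-en-2-yl) carbonate 5, C=CC(C)(C)OC(=O)OC(C)(C)C
Why: The same Tsuji–Trost O-allylation with zerovalent palladium again picks the 7-OH, which is more acidic by about two pKa units than the catechol hydroxyls and far more than the secondary alcohol, and the free allylic alcohol is not ionised under these neutral conditions.

Step 7
Reactants: 14 7-O-(1,1-dimethylallyl)-8-[(2R)-2-hydroxy-3-methylbut-3-en-1-yl]orobol
Product: 15 target, 3-(3,4-dihydroxyphenyl)-5,7-dihydroxy-8-[(2R)-2-hydroxy-3-methylbut-3-en-1-yl]-6-(3-methylbut-2-en-1-yl)-4H-chromen-4-one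
Conditions: toluene (degassed), 115 °C, sealed tube, 6 h
Reagents that add atoms: none
Why: Aromatic Claisen rearrangement, in which the [3,3] shift can end only at C6 because C8 is substituted (an ipso shift to C8 is reversible), and neutral heating leaves the allylic alcohol stereocentre untouched.

**Compound list**

1 | phloroglucinol (benzene-1,3,5-triol) | Oc1cc(O)cc(O)c1 | starting material
2 | 3,4-dihydroxyphenylacetic acid | OC(=O)Cc1ccc(O)c(O)c1 | starting material
3 | 2-(3,4-dihydroxyphenyl)-1-(2,4,6-trihydroxyphenyl)ethan-1-one (deoxybenzoin) | O=C(Cc1ccc(O)c(O)c1)c1c(O)cc(O)cc1O | intermediate (not isolated)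
4 | orobol, 3-(3,4-dihydroxyphenyl)-5,7-dihydroxy-4H-chromen-4-one | O=c1c(-c2ccc(O)c(O)c2)coc2cc(O)cc(O)c12 | intermediate
5 | tert-butyl (2-methylbut-3-en-2-yl) carbonate | C=CC(C)(C)OC(=O)OC(C)(C)C | starting material (reagent)
6 | 7-O-(1,1-dimethylallyl)orobol, 3-(3,4-dihydroxyphenyl)-5-hydroxy-7-[(2-methylbut-3-en-2-yl)oxy]-4H-chromen-4-one | O=c1c(-c2ccc(O)c(O)c2)coc2cc(OC(C)(C)C=C)cc(O)c12 | intermediate
7 | 5,3',4'-tri-O-acetyl-7-O-(1,1-dimethylallyl)orobol | CC(=O)Oc1ccc(-c2coc3cc(OC(C)(C)C=C)cc(OC(C)=O)c3c2=O)cc1OC(C)=O | intermediate (not isolated)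
8 | 5,3',4'-tri-O-acetyl-8-(3-methylbut-2-en-1-yl)orobol (7-OH free) | CC(=O)Oc1ccc(-c2coc3c(CC=C(C)C)c(O)cc(OC(C)=O)c3c2=O)cc1OC(C)=O | intermediate (not isolated)
9 | 5,7,3',4'-tetra-O-acetyl-8-(3-methylbut-2-en-1-yl)orobol | CC(=O)Oc1ccc(-c2coc3c(CC=C(C)C)c(OC(C)=O)cc(OC(C)=O)c3c2=O)cc1OC(C)=O | intermediate
10 | 2,5-dimethyl-1-oxo-2,5-diphenylpyrrolidin-1-ium tetrafluoroborate (trans, C2-symmetric; one enantiomer, its centres drawn without stereodescriptors throughout, including in 11) | O=[N+]1C(C)(c2ccccc2)CCC1(C)c1ccccc1.F[B-](F)(F)F | starting material (new chiral reagent, prepared beforehand, amine recovered)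
11 | trans-1-{[(2R)-3-methyl-1-(5,7,3',4'-tetra-O-acetylorobol-8-yl)but-3-en-2-yl]oxy}-2,5-dimethyl-2,5-diphenylpyrrolidin-1-ium tetrafluoroborate | C=C(C)[C@H](O[NH+]1C(C)(c2ccccc2)CCC1(C)c1ccccc1)Cc1c(OC(C)=O)cc(OC(C)=O)c2c(=O)c(-c3ccc(OC(C)=O)c(OC(C)=O)c3)coc12.F[B-](F)(F)F | intermediate (not isolated)
12 | 5,7,3',4'-tetra-O-acetyl-8-[(2R)-2-hydroxy-3-methylbut-3-en-1-yl]orobol | C=C(C)[C@H](O)Cc1c(OC(C)=O)cc(OC(C)=O)c2c(=O)c(-c3ccc(OC(C)=O)c(OC(C)=O)c3)coc12 | intermediate
13 | 8-[(2R)-2-hydroxy-3-methylbut-3-en-1-yl]orobol | C=C(C)[C@H](O)Cc1c(O)cc(O)c2c(=O)c(-c3ccc(O)c(O)c3)coc12 | intermediate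
14 | 7-O-(1,1-dimethylallyl)-8-[(2R)-2-hydroxy-3-methylbut-3-en-1-yl]orobol | C=C(C)[C@H](O)Cc1c(OC(C)(C)C=C)cc(O)c2c(=O)c(-c3ccc(O)c(O)c3)coc12 | intermediate
15 | 3-(3,4-dihydroxyphenyl)-5,7-dihydroxy-8-[(2R)-2-hydroxy-3-methylbut-3-en-1-yl]-6-(3-methylbut-2-en-1-yl)-4H-chromen-4-one | C=C(C)[C@H](O)Cc1c(O)c(CC=C(C)C)c(O)c2c(=O)c(-c3ccc(O)c(O)c3)coc12 | target

**Step count and risks**

Total steps: 7. Longest linear sequence: 7 (from phloroglucinol and 3,4-dihydroxyphenylacetic acid).

The three steps most likely to fail: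

Step 4, the new ene-type oxygenation. The enantioselectivity and its sense are unproven, and a slow ene reaction would leave room for hydride abstraction at the benzylic-allylic CH2. The fallback uses known chemistry, sets out from 9 and comes back at 13. Shi asymmetric epoxidation of 9 (1,2:4,5-di-O-isopropylidene-β-D-erythro-2,3-hexodiulo-2,6-pyranose, Oxone (2KHSO5·KHSO4·K2SO4), NaHCO3 buffer at pH 8, MeCN–dimethoxymethane–H2O, 0 °C) gives 5,7,3',4'-tetra-O-acetyl-8-{[(2R)-3,3-dimethyloxiran-2-yl]methyl}orobol F4; the 7-acetate keeps the phenol from opening the epoxide, and the spiro transition-state model predicts the (R) epoxide from the D-fructose-derived ketone. TMSOTf and 1,8-diazabicyclo[5.4.0]undec-7-ene in toluene (−20 °C → rt) open the epoxide at the tertiary carbon and remove a methyl proton, giving 5,7,3',4'-tetra-O-acetyl-8-[(2R)-3-methyl-2-(trimethylsilyloxy)but-3-en-1-yl]orobol F5 with the C–O bond at the stereocentre untouched. K2CO3 in MeOH then removes the silyl group and the four acetates to give 13.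

Step 3, the Claisen rearrangement to C8. Some C6 isomer may form, and the tertiary ether may lose isoprene. The fallback sets out from 4, replaces steps 2 and 3, and comes back at 9. Brief treatment with Ac2O in pyridine at rt gives 7,3',4'-tri-O-acetylorobol F1 (the chelated 5-OH stays free). Mitsunobu etherification with 3-methylbut-2-en-1-ol (PPh3, diisopropyl azodicarboxylate, THF) gives 7,3',4'-tri-O-acetyl-5-O-(3-methylbut-2-en-1-yl)orobol F2. Eu(fod)3 (europium tris(6,6,7,7,8,8,8-heptafluoro-2,2-dimethyloctane-3,5-dionate), 10 mol%, CHCl3, 60 °C) brings about the para-Claisen–Cope sequence (ortho shift to C6, then Cope shift to C8) to give 7,3',4'-tri-O-acetyl-8-(3-methylbut-2-en-1-yl)orobol F3. Ac2O with 4-(dimethylamino)pyridine in pyridine acetylates the 5-OH to give 9.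

Step 6, O-allylation of the now hindered 7-OH next to a free catechol and a secondary alcohol. The fallback sets out from 13, replaces steps 6 and 7, and comes back at 15. Direct C-prenylation of 13 with prenyl bromide (1.1 equiv) and KOH (2 equiv) in H2O–MeOH at 0 °C under argon alkylates the ambident 7-phenoxide at C6, the only free nucleophilic ring carbon. The yield is expected to be low, because O-alkylation competes, but the reaction type is known. This fallback makes no new compound (F0).

**Further compounds**

F1 | step 3 | 7,3',4'-tri-O-acetylorobol | CC(=O)Oc1ccc(-c2coc3cc(OC(C)=O)cc(O)c3c2=O)cc1OC(C)=O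
F2 | step 3 | 7,3',4'-tri-O-acetyl-5-O-(3-methylbut-2-en-1-yl)orobol | CC(=O)Oc1ccc(-c2coc3cc(OC(C)=O)cc(OCC=C(C)C)c3c2=O)cc1OC(C)=O
F3 | step 3 | 7,3',4'-tri-O-acetyl-8-(3-methylbut-2-en-1-yl)orobol | CC(=O)Oc1ccc(-c2coc3c(CC=C(C)C)c(OC(C)=O)cc(O)c3c2=O)cc1OC(C)=O
F4 | step 4 | 5,7,3',4'-tetra-O-acetyl-8-{[(2R)-3,3-dimethyloxiran-2-yl]methyl}orobol | CC1(C)[C@H](O1)Cc1c(OC(C)=O)cc(OC(C)=O)c2c(=O)c(-c3ccc(OC(C)=O)c(OC(C)=O)c3)coc12
F5 | step 4 | 5,7,3',4'-tetra-O-acetyl-8-[(2R)-3-methyl-2-(trimethylsilyloxy)but-3-en-1-yl]orobol | C=C(C)[C@H](O[Si](C)(C)C)Cc1c(OC(C)=O)cc(OC(C)=O)c2c(=O)c(-c3ccc(OC(C)=O)c(OC(C)=O)c3)coc12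
F0 | step 6 | none | none
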